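**Plan**

- Retrosynthesis: the quinone C2–O bond is cut first (phenoxide plus bromoquinone). Ring A is then dissolved completely by cutting C(OAr)–CH, C(Me)–C(O) and C(O)–CH, which leaves a chromium carbene carbon that carries the ring-B oxygen and a 3-methylbut-1-en-2-yl group, one CO ligand and propyne. The carbene C–O(ring B) bond is cut last.
- Enabling feature: ring A is a benzene with two para oxygens; the aryl-ether carbon lies between the isopropyl carbon and a CH, the methoxy carbon between the methyl carbon and the other CH. This is the substitution map of an aryloxy(alkenyl)carbene + CO + terminal alkyne benzannulation.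
- Forward order: thymol gives 6-bromo-4-methoxythymol, the common source of ring B (benzyl-protected catechol monoether) and of ring C (bromoquinone). Ring B exists first, ring A is grown on its oxygen, and the finished quinone ring C is attached last.
- Stereochemistry: none to set (see remark).

Key step: step 9

Remark on the chemistry: the target has no stereocentre, no stereogenic double bond and no axis expected to be configurationally stable, so it is a single achiral compound and no step controls configuration. In the SMILES of chromium complexes, carbene and CO ligands are drawn with formal double bonds to Cr, and an η6-arene bond is written as a dot.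

**Route**

Step 1
Reactants: 1 thymol
Product: 2 4-bromo-2-isopropyl-5-methylphenol
Conditions: NBS (1.0 equiv), MeCN, 0 °C → rt
Reagents that add atoms: N-bromosuccinimide, O=C1CCC(=O)N1Br
Why: Electrophilic aromatic bromination of a phenol with NBS should go para to the hydroxyl, which is also the least hindered activated position of thymol.

Step 2
Reactants: 2 4-bromo-2-isopropyl-5-methylphenol
Product: 3 2-isopropyl-4-methoxy-5-methylphenol (4-methoxythymol)
Conditions: NaOMe (4 equiv, in MeOH), CuBr (10 mol %), DMF, 110 °C, N2; aq. HCl work-up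
Reagents that add atoms: sodium methoxide, C[O-].[Na+]
Why: Copper(I)-catalysed Ullmann-type methoxylation of an aryl bromide, a reaction type established for 2-alkyl-4-bromophenols reacting as their phenoxides.

Step 3
Reactants: 3 2-isopropyl-4-methoxy-5-methylphenol
Product: 4 2-bromo-6-isopropyl-4-methoxy-3-methylphenol
Conditions: NBS (1.0 equiv), dry CH2Cl2, −20 → 0 °C, dark
Reagents that add atoms: N-bromosuccinimide, O=C1CCC(=O)N1Br
Why: Electrophilic bromination should occur ortho to the free hydroxyl (the stronger donor) at the only open ortho position, the other free ring position being shielded by isopropyl and methoxy.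

Step 4
Reactants: 4 2-bromo-6-isopropyl-4-methoxy-3-methylphenol
Product: 5 1-(benzyloxy)-2-bromo-6-isopropyl-4-methoxy-3-methylbenzene
Conditions: BnBr, K2CO3, DMF, rt → 50 °C
Reagents that add atoms: benzyl bromide, BrCc1ccccc1
Why: Williamson etherification of a phenoxide with a benzylic halide, which tolerates the two ortho substituents.

Step 5
Reactants: 5 1-(benzyloxy)-2-bromo-6-isopropyl-4-methoxy-3-methylbenzene
Product: 8 2-(benzyloxy)-3-isopropyl-5-methoxy-6-methylphenol, via aryllithium 6 (not isolated), via dimethyl arylboronate 7 (not isolated)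
Conditions: n-BuLi (1.1 equiv), THF, −78 °C; B(OMe)3, −78 °C → rt; then 30% H2O2, aq. NaOH, 0 °C → rt
Reagents that add atoms: hydrogen peroxide, OO
Why: Bromine–lithium exchange, borylation and alkaline peroxide oxidation (1,2-aryl shift from boron to oxygen) is the standard ipso-hydroxylation of an aryl bromide, and the cold aryllithium is trapped before it can attack the benzyl ether.

Step 6
Reactants: 9 3-methylbutan-2-one
Product: 10 (E)-3-methylbutan-2-one 2,4,6-triisopropylbenzenesulfonylhydrazone
Conditions: TrisNHNH2 (1.0 equiv), MeOH, cat. HCl, rt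
Reagents that add atoms: 2,4,6-triisopropylbenzenesulfonyl hydrazide, NNS(=O)(=O)c1c(C(C)C)cc(C(C)C)cc1C(C)C
Why: Acid-catalysed condensation of a ketone with a sulfonyl hydrazide, expected to give mainly the E hydrazone with the N–N bond anti to isopropyl.

Step 7
Reactants: 10 (E)-3-methylbutan-2-one 2,4,6-triisopropylbenzenesulfonylhydrazone; 11 chromium hexacarbonyl
Product: 14 tetramethylammonium pentacarbonyl(3-methyl-2-methylidenebutanoyl)chromate, via 2-lithio-3-methylbut-1-ene 12 (not isolated), via lithium acylchromate 13 (not isolated)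
Conditions: n-BuLi (2.0 equiv), THF, −78 → 0 °C (N2 evolution); Cr(CO)6, THF, 0 °C → rt; then Me4NBr, degassed H2O, CH2Cl2 extraction
Reagents that add atoms: tetramethylammonium bromide, C[N+](C)(C)C.[Br-]
Why: In this Shapiro reaction the hydrazone dianion forms at the methyl group and loses sulfinate and N2 to give the 2-lithioalkene, which adds to a CO ligand (Fischer acylmetalate synthesis); cation exchange gives the storable ammonium salt.

Step 8
Reactants: 14 tetramethylammonium pentacarbonyl(3-methyl-2-methylidenebutanoyl)chromate; 8 2-(benzyloxy)-3-isopropyl-5-methoxy-6-methylphenol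
Product: 16 pentacarbonyl{[2-(benzyloxy)-3-isopropyl-5-methoxy-6-methylphenoxy](3-methylbut-1-en-2-yl)methylidene}chromium(0), via acetoxycarbene complex 15 (not isolated)
Conditions: AcBr (1.0 equiv), CH2Cl2, −40 °C; then 8 (1.0 equiv), −40 → 0 °C; rapid filtration through silica, used at once
Reagents that add atoms: none
Why: O-Acylation of the acylmetalate gives an acyloxycarbene that behaves as a mixed anhydride, and the phenol displaces acetate at the carbene carbon by addition–elimination (Fischer carbene alkoxy exchange via the acyloxycarbene), so the hindered aryl–oxygen bond forms without any aryl coupling.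

Step 9
Reactants: 16 pentacarbonyl{[2-(benzyloxy)-3-isopropyl-5-methoxy-6-methylphenoxy](3-methylbut-1-en-2-yl)methylidene}chromium(0); 17 propyne
Product: 19 4-[2-(benzyloxy)-3-isopropyl-5-methoxy-6-methylphenoxy]-5-isopropyl-2-methylphenol, via tricarbonylchromium arene complex 18 (not isolated)
Conditions: propyne (3 equiv, THF solution), THF (0.05 M), 50 °C, sealed tube, Ar; then air, Et2O, rt
Reagents that add atoms: none
Why: Loss of one CO from 16 lets propyne coordinate and insert into the Cr=C bond with its CH terminus bonding to the carbene carbon; CO insertion then gives a chromium-bound dienylketene, 6π-electrocyclisation joins the ketene carbon to the alkene CH2, and tautomerisation of the cyclohexadienone gives the Cr(CO)3-bound 4-aryloxyphenol, which air frees from the metal. The closest known reaction type is the Dötz benzannulation of alkenyl(aryloxy)carbene chromium complexes with terminal alkynes to give diaryl ethers. Ring A closes in this 6π-electrocyclic (formally [3+2+1]) mode, forming C(OAr)–CH, C(Me)–C(OH) and C(OH)–CH. No stereocentre arises. The step needs the alkyne methyl next to the CO-derived carbon, which the steric difference between the two ends of a terminal alkyne secures, and phenol formation over cyclopentadiene, furan or cyclobutenone products, which an alkenyl (not aryl) carbene, THF and moderate temperature favour.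

Step 10
Reactants: 19 4-[2-(benzyloxy)-3-isopropyl-5-methoxy-6-methylphenoxy]-5-isopropyl-2-methylphenol
Product: 20 1-(benzyloxy)-2-(2-isopropyl-4-methoxy-5-methylphenoxy)-6-isopropyl-4-methoxy-3-methylbenzene
Conditions: MeI, K2CO3, acetone, reflux
Reagents that add atoms: iodomethane, CI
Why: Williamson O-methylation of the only free phenol, carried out promptly because 4-aryloxyphenols are air-sensitive.

Step 11
Reactants: 20 1-(benzyloxy)-2-(2-isopropyl-4-methoxy-5-methylphenoxy)-6-isopropyl-4-methoxy-3-methylbenzene
Product: 21 2-(2-isopropyl-4-methoxy-5-methylphenoxy)-6-isopropyl-4-methoxy-3-methylphenol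
Conditions: H2 (1 atm), 10% Pd/C, EtOAc–EtOH, rt
Reagents that add atoms: none
Why: Catalytic hydrogenolysis cleaves the benzyl aryl ether, and the diaryl ether and methyl ethers are inert under these conditions.

Step 12
Reactants: 4 2-bromo-6-isopropyl-4-methoxy-3-methylphenol
Product: 22 2-bromo-6-isopropyl-3-methylcyclohexa-2,5-diene-1,4-dione
Conditions: (NH4)2Ce(NO3)6 (2.2 equiv), MeCN–H2O 3:1, 0 °C
Reagents that add atoms: water, O
Why: Ceric ammonium nitrate oxidation of a 4-methoxyphenol gives the p-benzoquinone by water attack at the methoxy-bearing carbon and loss of methanol, and the ring bromine is retained.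

Step 13
Reactants: 21 2-(2-isopropyl-4-methoxy-5-methylphenoxy)-6-isopropyl-4-methoxy-3-methylphenol; 22 2-bromo-6-isopropyl-3-methylcyclohexa-2,5-diene-1,4-dione
Product: 23 2-[2-(2-isopropyl-4-methoxy-5-methylphenoxy)-6-isopropyl-4-methoxy-3-methylphenoxy]-6-isopropyl-3-methylcyclohexa-2,5-diene-1,4-dione
Conditions: Cs2CO3 (1.5 equiv), 22 (1.2 equiv), MeCN, 0 °C → rt, Ar, dark
Reagents that add atoms: none
Why: Addition–elimination of a phenoxide on a 2-bromoquinone (vinylogous acyl substitution): attack at the bromine-bearing carbon, β to the C4 carbonyl, is followed by loss of bromide, as is known for 2-bromo-3-methylquinones.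

**Compound list**

1 | thymol | Cc1ccc(C(C)C)c(O)c1 | starting material
2 | 4-bromo-2-isopropyl-5-methylphenol | Cc1cc(O)c(C(C)C)cc1Br | intermediate
3 | 2-isopropyl-4-methoxy-5-methylphenol | COc1cc(C(C)C)c(O)cc1C | intermediate
4 | 2-bromo-6-isopropyl-4-methoxy-3-methylphenol | COc1cc(C(C)C)c(O)c(Br)c1C | intermediate
5 | 1-(benzyloxy)-2-bromo-6-isopropyl-4-methoxy-3-methylbenzene | COc1cc(C(C)C)c(OCc2ccccc2)c(Br)c1C | intermediate
6 | [2-(benzyloxy)-3-isopropyl-5-methoxy-6-methylphenyl]lithium | [Li]c1c(C)c(OC)cc(C(C)C)c1OCc1ccccc1 | intermediate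
7 | dimethyl [2-(benzyloxy)-3-isopropyl-5-methoxy-6-methylphenyl]boronate | COB(OC)c1c(C)c(OC)cc(C(C)C)c1OCc1ccccc1 | intermediate
8 | 2-(benzyloxy)-3-isopropyl-5-methoxy-6-methylphenol | Oc1c(C)c(OC)cc(C(C)C)c1OCc1ccccc1 | intermediate
9 | 3-methylbutan-2-one | CC(C)C(C)=O | starting material
10 | (E)-3-methylbutan-2-one 2,4,6-triisopropylbenzenesulfonylhydrazone | CC(C)/C(C)=N/NS(=O)(=O)c1c(C(C)C)cc(C(C)C)cc1C(C)C | intermediate
11 | chromium hexacarbonyl | O=C=[Cr](=C=O)(=C=O)(=C=O)(=C=O)=C=O | starting material
12 | 2-lithio-3-methylbut-1-ene | [Li]C(=C)C(C)C | intermediate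
13 | lithium pentacarbonyl(3-methyl-2-methylidenebutanoyl)chromate | C=C(C(C)C)C([O-])=[Cr](=C=O)(=C=O)(=C=O)(=C=O)=C=O.[Li+] | intermediate
14 | tetramethylammonium pentacarbonyl(3-methyl-2-methylidenebutanoyl)chromate | C=C(C(C)C)C([O-])=[Cr](=C=O)(=C=O)(=C=O)(=C=O)=C=O.C[N+](C)(C)C | intermediate
15 | pentacarbonyl[acetoxy(3-methylbut-1-en-2-yl)methylidene]chromium(0) | C=C(C(C)C)C(OC(C)=O)=[Cr](=C=O)(=C=O)(=C=O)(=C=O)=C=O | intermediate
16 | pentacarbonyl{[2-(benzyloxy)-3-isopropyl-5-methoxy-6-methylphenoxy](3-methylbut-1-en-2-yl)methylidene}chromium(0) | C=C(C(C)C)C(Oc1c(C)c(OC)cc(C(C)C)c1OCc1ccccc1)=[Cr](=C=O)(=C=O)(=C=O)(=C=O)=C=O | intermediate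
17 | propyne | CC#C | starting material
18 | tricarbonylchromium η6 complex of 19 (metal on the new ring A) | Cc1cc(Oc2c(C)c(OC)cc(C(C)C)c2OCc2ccccc2)c(C(C)C)cc1O.O=C=[Cr](=C=O)=C=O | intermediate
19 | 4-[2-(benzyloxy)-3-isopropyl-5-methoxy-6-methylphenoxy]-5-isopropyl-2-methylphenol | Cc1cc(Oc2c(C)c(OC)cc(C(C)C)c2OCc2ccccc2)c(C(C)C)cc1O | intermediate
20 | 1-(benzyloxy)-2-(2-isopropyl-4-methoxy-5-methylphenoxy)-6-isopropyl-4-methoxy-3-methylbenzene | COc1cc(C(C)C)c(Oc2c(C)c(OC)cc(C(C)C)c2OCc2ccccc2)cc1C | intermediate
21 | 2-(2-isopropyl-4-methoxy-5-methylphenoxy)-6-isopropyl-4-methoxy-3-methylphenol | COc1cc(C(C)C)c(Oc2c(C)c(OC)cc(C(C)C)c2O)cc1C | intermediate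
22 | 2-bromo-6-isopropyl-3-methylcyclohexa-2,5-diene-1,4-dione | CC1=C(Br)C(=O)C(C(C)C)=CC1=O | intermediate
23 | 2-[2-(2-isopropyl-4-methoxy-5-methylphenoxy)-6-isopropyl-4-methoxy-3-methylphenoxy]-6-isopropyl-3-methylcyclohexa-2,5-diene-1,4-dione | COc1cc(C(C)C)c(Oc2c(C)c(OC)cc(C(C)C)c2OC2=C(C)C(=O)C=C(C(C)C)C2=O)cc1C | target

**Step count**

Total steps: 13. Longest linear sequence: 10 steps (1, 2, 3, 4, 5, 8, 9, 10, 11, 13).

**Steps most likely to fail**

1. Step 9 (benzannulation). The electrophilic aryloxycarbene may decompose thermally faster than the alkyne inserts. CO insertion may also be bypassed in favour of five-membered-ring products, and the volatile alkyne may be lost from solution. The fallback sets out from phenol 8 and delivers ring A as a preformed aryl group. Commercial carvacrol methyl ether (5-isopropyl-2-methylanisole) should react with I2, mCPBA and TsOH in CH2Cl2, iodination going para to methoxy, to give bis(2-isopropyl-4-methoxy-5-methylphenyl)iodonium tosylate F1. The potassium salt of 8 (t-BuOK, THF, rt → 50 °C) is then arylated by F1 in a metal-free diaryliodonium coupling, a method known to tolerate ortho-crowded partners. This comes back to the route at 20.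

2. Step 8 (aryloxycarbene formation). The doubly ortho-substituted phenol may attack the carbene carbon so slowly that the labile acetoxycarbene decomposes first, or the phenol may add in conjugate fashion to the unsubstituted alkene terminus. The fallback reverses the roles so that the crowded ring B is the electrophile. It sets out from 3 and 5, which are joined by a ligand-accelerated Ullmann ether coupling (CuI, picolinic acid or 2,2,6,6-tetramethylheptane-3,5-dione, Cs2CO3, DMSO or NMP, 110–130 °C), and comes back to the route at 20. It makes no compound outside the route (F0).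

3. Step 13 (quinone attachment). The very electron-rich phenoxide may transfer an electron to the bromoquinone instead of adding to it, or may add at the unsubstituted quinone CH rather than at the bromine-bearing carbon. The fallback attaches ring C at the phenol oxidation level and oxidises last. It sets out from 21 and 5: copper-catalysed Ullmann coupling (conditions as above, forcing) should give 1-(benzyloxy)-2-[2-(2-isopropyl-4-methoxy-5-methylphenoxy)-6-isopropyl-4-methoxy-3-methylphenoxy]-6-isopropyl-4-methoxy-3-methylbenzene F2. Hydrogenolysis (H2, Pd/C) then gives 2-[2-(2-isopropyl-4-methoxy-5-methylphenoxy)-6-isopropyl-4-methoxy-3-methylphenoxy]-6-isopropyl-4-methoxy-3-methylphenol F3. PhI(OAc)2 in MeCN–H2O should oxidise only this free 4-methoxyphenol ring to the p-quinone, the fully etherified rings A and B being inert, and so comes back to the route at 23.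

**Further compounds**

F0 | step 8 | none | none
F1 | step 9 | bis(2-isopropyl-4-methoxy-5-methylphenyl)iodonium 4-methylbenzenesulfonate | COc1cc(C(C)C)c([I+]c2cc(C)c(OC)cc2C(C)C)cc1C.Cc1ccc(S(=O)(=O)[O-])cc1
F2 | step 13 | 1-(benzyloxy)-2-[2-(2-isopropyl-4-methoxy-5-methylphenoxy)-6-isopropyl-4-methoxy-3-methylphenoxy]-6-isopropyl-4-methoxy-3-methylbenzene | COc1cc(C(C)C)c(Oc2c(C)c(OC)cc(C(C)C)c2Oc2c(C)c(OC)cc(C(C)C)c2OCc2ccccc2)cc1C
F3 | step 13 | 2-[2-(2-isopropyl-4-methoxy-5-methylphenoxy)-6-isopropyl-4-methoxy-3-methylphenoxy]-6-isopropyl-4-methoxy-3-methylphenol | COc1cc(C(C)C)c(Oc2c(C)c(OC)cc(C(C)C)c2Oc2c(C)c(OC)cc(C(C)C)c2O)cc1C
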